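**Retrosynthetic overview**

1. Target 16 ⇐ tetra-MOM ether 15 by global acetal cleavage. No ring is built: both benzene rings are bought, and the only ring operated on is an oxirane that is opened.
2. 15 ⇐ one-flask union of three pieces at the two bonds flanking the carbinol: aryl Grignard 11 opens epoxy Weinreb amide 10 at C3 (ring B–CH2 bond), then aryllithium 13 adds to the amide (ring A–C(=O) bond).
3. 13 ⇐ mirror-symmetric 2-prenylresorcinol bis-MOM ether 4 by desymmetrising ortho-lithiation (both free ortho positions are equivalent and give the same 2,4-dioxy-3-prenylphenyl unit); 4 ⇐ resorcinol.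
4. 11 ⇐ aryl bromide 8 ⇐ 3,5-dibromocatechol by ortho-selective Br/Li exchange and prenylation.
5. The stereocentre is bought as potassium (R)-glycidate (→ 10); C2 is never touched, so (R) is carried unchanged into 16.

Assumption: 5 and 9 are taken as catalogue chemicals, and the target is the (R)-enantiomer encoded by the given SMILES.

**Route**

Step 1
Reactants: 1 resorcinol
Product: 2 1,3-bis(methoxymethoxy)benzene
Conditions: NaH (2.4 equiv), MOMCl (2.4 equiv), THF/DMF, 0 °C to rt
Reagents that add atoms: chloromethyl methyl ether (MOMCl), COCCl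
Why: Williamson-type O-alkylation of the bis-phenoxide installs acetals that protect the phenols and later direct both lithiations of this ring.

Step 2
Reactants: 2 1,3-bis(methoxymethoxy)benzene
Product: 4 1,3-bis(methoxymethoxy)-2-(3-methylbut-2-en-1-yl)benzene, via aryllithium 3 (not isolated)
Conditions: n-BuLi (1.1 equiv), THF, 0 °C to rt, 1.5 h; then prenyl bromide (1.2 equiv), −78 °C to rt
Reagents that add atoms: prenyl bromide (1-bromo-3-methylbut-2-ene), CC(C)=CCBr
Why: Directed ortho-metalation takes place at the carbon flanked by both OMOM groups, and SN2 alkylation of the aryllithium at the primary allylic carbon gives the linear prenyl arene, which keeps the mirror symmetry of resorcinol.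

Step 3
Reactants: 5 3,5-dibromocatechol
Product: 6 1,5-dibromo-2,3-bis(methoxymethoxy)benzene
Conditions: NaH (2.4 equiv), MOMCl (2.4 equiv), THF/DMF, 0 °C to rt
Reagents that add atoms: chloromethyl methyl ether (MOMCl), COCCl
Why: Williamson-type O-alkylation of the catechol dianion gives the bis-acetal needed to steer the halogen–metal exchange and to survive the organometallic steps.

Step 4
Reactants: 6 1,5-dibromo-2,3-bis(methoxymethoxy)benzene
Product: 8 5-bromo-1,2-bis(methoxymethoxy)-3-(3-methylbut-2-en-1-yl)benzene, via aryllithium 7 (not isolated)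
Conditions: n-BuLi (1.0 equiv), THF, −78 °C, 20 min; then prenyl bromide (1.5 equiv), −78 to 0 °C
Reagents that add atoms: prenyl bromide (1-bromo-3-methylbut-2-ene), CC(C)=CCBr
Why: Bromine–lithium exchange is fastest at the bromine ortho to an OMOM group (chelation and inductive stabilisation, as with 2,4-dibromoanisole), and SN2 alkylation of that aryllithium installs the prenyl group while the remote bromine is kept for step 6.

Step 5
Reactants: 9 potassium (2R)-oxirane-2-carboxylate
Product: 10 (2R)-N-methoxy-N-methyloxirane-2-carboxamide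
Conditions: MeNHOMe·HCl (1.1 equiv), DCC (1.1 equiv), HOBt (10 mol %), CH2Cl2/DMF, 0 °C to rt
Reagents that add atoms: N,O-dimethylhydroxylamine hydrochloride, CNOC.Cl
Why: Carbodiimide amide coupling of an epoxy-carboxylate salt with an amine hydrochloride (routine for epoxysuccinyl peptides) runs under near-neutral conditions that leave the oxirane closed and never involve C2, so the (R)-centre is retained.

Step 6
Reactants: 8 5-bromo-1,2-bis(methoxymethoxy)-3-(3-methylbut-2-en-1-yl)benzene; 10 (2R)-N-methoxy-N-methyloxirane-2-carboxamide; 4 1,3-bis(methoxymethoxy)-2-(3-methylbut-2-en-1-yl)benzene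
Product: 15 (2R)-1-[2,4-bis(methoxymethoxy)-3-(3-methylbut-2-en-1-yl)phenyl]-3-[3,4-bis(methoxymethoxy)-5-(3-methylbut-2-en-1-yl)phenyl]-2-hydroxypropan-1-one, via Grignard reagent 11 (not isolated), via magnesium alkoxide 12 (not isolated), via aryllithium 13 (not isolated), via tetrahedral adduct 14 (not isolated)
Conditions: flask 1: 8, Mg, THF, 45 °C, then added slowly to 10 (1.1 equiv), CuBr·SMe2 (10 mol %), THF, −45 °C, 1 h; flask 2: 4 (1.8 equiv), n-BuLi (1.7 equiv), TMEDA, THF, 0 °C, 1.5 h; flask 2 into flask 1 at −78 °C, then −10 °C, 2 h; aq. NH4Cl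
Reagents that add atoms: none
Why: Proposed new method: a one-flask three-component union in which copper-catalysed SN2 opening of the glycidic amide at its unsubstituted C3 by the aryl Grignard (closest precedent: copper-catalysed ArMgBr opening of methyl glycidate to 3-aryl-lactates) should outrun carbonyl attack at −45 °C and leaves the (R)-centre untouched as its magnesium alkoxide, after which the mirror-symmetric arene 4, desymmetrised by directed ortho-lithiation at one of its two equivalent positions next to OMOM, adds once to the amide (Weinreb ketone synthesis on an α-alkoxide amide, where the N-methoxy chelate 14 blocks over-addition and the adjacent alkoxide blocks enolisation and hence racemisation).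

Step 7
Reactants: 15 (2R)-1-[2,4-bis(methoxymethoxy)-3-(3-methylbut-2-en-1-yl)phenyl]-3-[3,4-bis(methoxymethoxy)-5-(3-methylbut-2-en-1-yl)phenyl]-2-hydroxypropan-1-one
Product: 16 (2R)-1-[2,4-dihydroxy-3-(3-methylbut-2-en-1-yl)phenyl]-3-[3,4-dihydroxy-5-(3-methylbut-2-en-1-yl)phenyl]-2-hydroxypropan-1-one
Conditions: 3 M aq. HCl/MeOH (1:5), 45 °C, 2–4 h, monitored and stopped at full conversion
Reagents that add atoms: none
Why: Acid-catalysed acetal exchange with methanol removes the four aryl MOM groups as dimethoxymethane under conditions commonly used on prenylated flavonoids, and the carbinol centre survives because acid enolisation of the hydrogen-bonded aryl ketone is slow at this temperature.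

**Compound list**

1 | resorcinol (benzene-1,3-diol) | Oc1cccc(O)c1 | starting material
2 | 1,3-bis(methoxymethoxy)benzene | COCOc1cccc(OCOC)c1 | intermediate
3 | [2,6-bis(methoxymethoxy)phenyl]lithium (in-flask species) | [Li]c1c(OCOC)cccc1OCOC | intermediate
4 | 1,3-bis(methoxymethoxy)-2-(3-methylbut-2-en-1-yl)benzene | COCOc1cccc(OCOC)c1CC=C(C)C | intermediate
5 | 3,5-dibromocatechol (3,5-dibromobenzene-1,2-diol) | Oc1cc(Br)cc(Br)c1O | starting material
6 | 1,5-dibromo-2,3-bis(methoxymethoxy)benzene (bis-MOM ether of 5) | COCOc1cc(Br)cc(Br)c1OCOC | intermediate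
7 | [5-bromo-2,3-bis(methoxymethoxy)phenyl]lithium (in-flask species) | COCOc1cc(Br)cc([Li])c1OCOC | intermediate
8 | 5-bromo-1,2-bis(methoxymethoxy)-3-(3-methylbut-2-en-1-yl)benzene | COCOc1cc(Br)cc(CC=C(C)C)c1OCOC | intermediate
9 | potassium (2R)-oxirane-2-carboxylate (potassium (R)-glycidate) | [K+].[O-]C(=O)[C@H]1CO1 | starting material
10 | (2R)-N-methoxy-N-methyloxirane-2-carboxamide | CON(C)C(=O)[C@H]1CO1 | intermediate
11 | [3,4-bis(methoxymethoxy)-5-(3-methylbut-2-en-1-yl)phenyl]magnesium bromide (in-flask species) | CC(C)=CCc1cc([Mg]Br)cc(OCOC)c1OCOC | intermediate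
12 | bromomagnesium (2R)-3-[3,4-bis(methoxymethoxy)-5-(3-methylbut-2-en-1-yl)phenyl]-1-[methoxy(methyl)amino]-1-oxopropan-2-olate (in-flask species) | CC(C)=CCc1cc(C[C@@H](O[Mg]Br)C(=O)N(C)OC)cc(OCOC)c1OCOC | intermediate
13 | [2,4-bis(methoxymethoxy)-3-(3-methylbut-2-en-1-yl)phenyl]lithium (in-flask species) | COCOc1ccc([Li])c(OCOC)c1CC=C(C)C | intermediate
14 | O1-lithio O2-bromomagnesio tetrahedral adduct of 13 and 12, the 1-[methoxy(methyl)amino]propane-1,2-diolate (2R; C1 undefined and lost on work-up; in-flask species) | CC(C)=CCc1cc(C[C@@H](O[Mg]Br)C(O[Li])(N(C)OC)c2ccc(OCOC)c(CC=C(C)C)c2OCOC)cc(OCOC)c1OCOC | intermediate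
15 | (2R)-1-[2,4-bis(methoxymethoxy)-3-(3-methylbut-2-en-1-yl)phenyl]-3-[3,4-bis(methoxymethoxy)-5-(3-methylbut-2-en-1-yl)phenyl]-2-hydroxypropan-1-one | CC(C)=CCc1cc(C[C@@H](O)C(=O)c2ccc(OCOC)c(CC=C(C)C)c2OCOC)cc(OCOC)c1OCOC | intermediate
16 | (2R)-1-[2,4-dihydroxy-3-(3-methylbut-2-en-1-yl)phenyl]-3-[3,4-dihydroxy-5-(3-methylbut-2-en-1-yl)phenyl]-2-hydroxypropan-1-one (CNP0286988.1) | CC(C)=CCc1cc(C[C@@H](O)C(=O)c2ccc(O)c(CC=C(C)C)c2O)cc(O)c1O | target

**Totals**

Total step count: 7. Longest linear sequence: 4 steps (1 → 2 → 4 → 15 → 16 through steps 1, 2, 6, 7; the arm 5 → 6 → 8 → 15 → 16 is equally long).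

**Steps most likely to fail, with fallbacks**

Step 6 is the riskiest. The Grignard reagent may attack the Weinreb carbonyl of 10 instead of the epoxide, and the hindered aryllithium 13 may add sluggishly to the alkoxide-bearing amide. The fallback sets out from 9 and never lets a Grignard reagent meet a Weinreb amide; every stage is isolated. 9 is O-methylated (MeI, DMF, rt) to methyl (2R)-oxirane-2-carboxylate F1. Grignard reagent 11, made from 8 and Mg as before, opens F1 at C3 (CuBr·SMe2 10 mol %, THF, −40 °C) to give methyl (2R)-3-[3,4-bis(methoxymethoxy)-5-(3-methylbut-2-en-1-yl)phenyl]-2-hydroxypropanoate F2. F2 is converted with MeNHOMe·HCl and i-PrMgCl (THF, −20 °C) into (2R)-3-[3,4-bis(methoxymethoxy)-5-(3-methylbut-2-en-1-yl)phenyl]-2-hydroxy-N-methoxy-N-methylpropanamide F3. F3 is deprotonated with i-PrMgCl (1 equiv) and treated with 13 (1.5 equiv, from 4 as before; THF, −78 to 0 °C; aq. NH4Cl), which returns the route at 15.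

Step 7 is next. Protic acid can cyclise the ortho-prenylphenols to chromans and may slowly epimerise the ketol. The fallback sets out from 15 and replaces hydrolysis by a proton-free silyl transfer. TMSOTf (8 equiv) and 2,2'-bipyridyl (12 equiv) in MeCN at 0 °C to rt convert the four aryl MOM ethers and the free alcohol into the pentakis(trimethylsilyl) ether (2R)-1-[2,4-bis(trimethylsilyloxy)-3-(3-methylbut-2-en-1-yl)phenyl]-3-[3,4-bis(trimethylsilyloxy)-5-(3-methylbut-2-en-1-yl)phenyl]-2-(trimethylsilyloxy)propan-1-one F4, the MOM carbon being captured by bipyridyl. F4 is desilylated with MeOH and a trace of citric acid at rt, which returns the route at 16.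

Step 4 is third. The aryllithium can be butylated by the 1-bromobutane formed in the exchange, attack prenyl bromide at its tertiary end, or undergo Wurtz-type scrambling. The fallback sets out from 6 and builds the prenyl group by olefin metathesis instead of alkylation. Aryllithium 7, generated as before, is trapped with allyl bromide, which has no α/γ ambiguity, to give 5-bromo-1,2-bis(methoxymethoxy)-3-(prop-2-en-1-yl)benzene F5. Cross-metathesis of F5 with excess 2-methylbut-2-ene (second-generation Grubbs catalyst RuCl2(=CHPh)(H2IMes)(PCy3), CH2Cl2, 40 °C) returns the route at 8.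

**Further compounds**

F1 | step 6 | methyl (2R)-oxirane-2-carboxylate | COC(=O)[C@H]1CO1
F2 | step 6 | methyl (2R)-3-[3,4-bis(methoxymethoxy)-5-(3-methylbut-2-en-1-yl)phenyl]-2-hydroxypropanoate | CC(C)=CCc1cc(C[C@@H](O)C(=O)OC)cc(OCOC)c1OCOC
F3 | step 6 | (2R)-3-[3,4-bis(methoxymethoxy)-5-(3-methylbut-2-en-1-yl)phenyl]-2-hydroxy-N-methoxy-N-methylpropanamide | CC(C)=CCc1cc(C[C@@H](O)C(=O)N(C)OC)cc(OCOC)c1OCOC
F4 | step 7 | (2R)-1-[2,4-bis(trimethylsilyloxy)-3-(3-methylbut-2-en-1-yl)phenyl]-3-[3,4-bis(trimethylsilyloxy)-5-(3-methylbut-2-en-1-yl)phenyl]-2-(trimethylsilyloxy)propan-1-one | CC(C)=CCc1cc(C[C@@H](O[Si](C)(C)C)C(=O)c2ccc(O[Si](C)(C)C)c(CC=C(C)C)c2O[Si](C)(C)C)cc(O[Si](C)(C)C)c1O[Si](C)(C)C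
F5 | step 4 | 5-bromo-1,2-bis(methoxymethoxy)-3-(prop-2-en-1-yl)benzene | C=CCc1cc(Br)cc(OCOC)c1OCOC
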